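Nobody can sample the flask before it runs, so borrow its rate from the earlier runs, and first ask which numbers need care.

| flask | substrate | reagent in the second phase | remark | time | volume of the second phase over the first |
|---|---|---|---|---|---|
| south | 0.035 M | 0.0375 M | run made earlier |  |  |
| south-west | 0.055 M | 0.0375 M | run made earlier |  |  |
| north-west | 0.025 M | 0.056 M | run made earlier |  |  |
| flask | 0.025 M | 0.0375 M |  | 20 h | 1.0 |

| run | time / h | target / % | substrate / % |
|---|---|---|---|
| south | 3.00 | 2.1 | 98.7 |
| south | 6.00 | 3.8 | 96.3 |
| south | 10.0 | 6.5 | 92.6 |
| south | 15.0 | 9.7 | 89.7 |
| south | 20.0 | 11.5 | 87.1 |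
| south | 25.0 | 13.4 | 85.6 |
| south-west | 1.33 | 1.2 | 99.8 |
| south-west | 4.00 | 2.2 | 97.9 |
| south-west | 6.00 | 4.1 | 96.5 |
| south-west | 10.0 | 5.7 | 93.6 |
| south-west | 15.0 | 9.0 | 90.9 |
| south-west | 20.0 | 10.6 | 88.6 |
| south-west | 25.0 | 13.0 | 86.6 |
| north-west | 2.00 | 1.0 | 98.9 |
| north-west | 6.00 | 5.8 | 93.8 |
| north-west | 12.0 | 11.5 | 88.0 |
| north-west | 15.0 | 14.1 | 85.6 |
| north-west | 25.0 | 19.0 | 78.4 |

(readings scatter by 0.3 percentage points)

- in the second phase: reagent in the second phase; everything else is in the first
- charges count per volume of the first phase; a concentration in a rate is the amount of a species over the volume of its own phase; every rate counts per litre of the first phase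
- the earlier runs hold the two phases in the same ratio of volumes as the flask asked about

- amount of target at 20 h, in percent of the substrate charged
- the change that raises the amount of target at 20 h, in percent of the substrate charged most ("none" if none brings more than 2 percentage points) (oak / elm / none)
- amount of target at 20 h, in percent of the substrate charged, after oak

- oak: doubling the transfer coefficient of the reagent in the second phase, all else as stated
- elm: doubling the amount of reagent in the second phase, all else as stated

1. Test the substrate. From the south run to the south-west run it rises from 0.035 M to 0.055 M, yet target at 20.0 h moves from 11.5% to 10.6%. An error here costs little.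

2. Test the reagent in the second phase. From the south run to the north-west run its charge grows by a factor 1.49, and target at 15.0 h grows by 1.45. This number matters, but the flask has the south charge, 0.0375 M.

3. Integrate. Let Y be the target share and f the share of remaining substrate converted per hour, so that dY/dt = f(1 − Y), a pseudo-first-order rate. Then f = −ln(1 − Y)/t, which gives 0.00611 h⁻¹ for the south run and 0.00560 h⁻¹ for the south-west run.

4. Extend that line to the flask's substrate: 0.00636 h⁻¹. This is my estimate of the flask's run constant, the share of remaining substrate turned into target each hour. My reckoning gives 11.9% at 20 h, and 22.5% with doubled reagent. The earlier runs show no change of transfer, so I give no number for oak.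

5. The forecast says 12%, elm and 12.6% after oak: “Elm nearly doubles the rate”.

6. The flask gives 12.6%. The best change is elm, which adds 8.1 percentage points, while oak adds 3.6 points and reaches 16.2%.

    reagent in the reaction phase ⇌ reagent in the second phase, rate k1*([reagent in the reaction phase] - [reagent in the second phase]/K1) per volume of the first phase (partition coefficient = 1.70, kL = 0.0740 h⁻¹)
    substrate + reagent in the reaction phase → target (k = 3.70 L mol⁻¹ h⁻¹)
    reagent in the reaction phase + target → over-reacted product (k = 3.20 L mol⁻¹ h⁻¹)
    reagent in the reaction phase → decomposed reagent (k = 0.320 h⁻¹)
    2 reagent in the reaction phase → homo dimer (k = 15.0 L mol⁻¹ h⁻¹)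

7. The flask's own reading gives a run constant of 0.00672 h⁻¹, close to f. Applied to the same flask stopped at 12 h, f gives 7.35%, but that flask holds 8.40%, a constant of 0.00731 h⁻¹, above the value at 20 h. Two things together hold this flask at 12.6%: the reading at 20 h and not ten times later, and the conversion of reagent in the reaction phase into decomposed reagent. With that conversion taken away, the flask makes 20.8% at 20 h, and left until 200 h it makes 23.1%.

The runs are calculated for substances that don't exist, and the scatter is random.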